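## Retrosynthetic overview

- The side chain is cut at the C3 ester: an 8,9-acetonide-protected eremophilenol is acylated with (R)-5-(angeloyloxy)hex-2-ynoic acid, and the (Z)-enoate is made afterwards by Lindlar reduction.
- The 8β,9β-diol and the C7 isopropenyl group both come from one cyclopropyl carbinol: its homoallyl rearrangement gives the C8=C9 alkene (for OsO4) and a C11 tertiary alcohol (dehydrated later).
- Ring A is closed last, onto ring B, by forming C4–C5: a C4 radical, made by hydrogen-atom transfer to a vinyl ketal, adds 6-endo to the C10=C5–C9=O enone.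
- Ring B, C14 and C11–C13 (ten carbons) come from (+)-3-carene via car-3-en-5-one; the chain C1–C4/C15 is attached at C10 by iodination and B-alkyl Suzuki coupling.
- Enabling feature: the C9 oxygen is 1,3 to C5 across C10, so a C9 ketone makes C5 the β-carbon of a ring-B enone (C3/C9 are 1,5-dioxygenated across C4–C5). The C7-isopropenyl/C8-oxygen pair maps onto the gem-dimethylcyclopropane of the carane, which blocks the β face of ring B.

Key step: step 6

Remark: eremophilane numbering is used for the decalins (ring A = C1–C5, C10; ring B = C5–C10; C14 on C5, C15 on C4, C11–C13 on C7), and β is the face carrying C14 and C15. The target is (3R,4R,5R,7R,8S,9R,10S), with a (2Z,5R) side chain and a (Z) angelate. (+)-3-Carene, 1,5-dichloropentan-3-one, (R)-pent-4-yn-2-ol and angelic acid are taken as commercial.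

## Route

Step 1
Reactants: 1 (+)-3-carene
Product: 2 car-3-en-5-one [(1R,6S)-4,7,7-trimethylbicyclo[4.1.0]hept-3-en-2-one]
Conditions: CrO3, 3,5-dimethylpyrazole, CH2Cl2, −20 °C
Reagents that add atoms: chromium trioxide O=[Cr](=O)=O
Why: Chromium-mediated allylic C–H oxidation should attack the ring CH2 next to the unsubstituted alkene carbon and give the β-methyl enone without touching the two stereocentres.

Step 2
Reactants: 2 car-3-en-5-one
Product: 3 (1R,6S)-3-iodo-4,7,7-trimethylbicyclo[4.1.0]hept-3-en-2-one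
Conditions: I2, pyridine, DMAP (cat.), CH2Cl2, rt
Reagents that add atoms: iodine II
Why: Pyridine-mediated α-iodination of an enone (conjugate addition, iodination of the enolate, elimination) should place iodine on C10, the only enone α-carbon.

Step 3
Reactants: 4 1,5-dichloropentan-3-one
Product: 5 2,2-bis(2-chloroethyl)-1,3-dioxolane
Conditions: ethylene glycol, TsOH·H2O (cat.), benzene, reflux, Dean–Stark
Reagents that add atoms: ethylene glycol OCCO
Why: Acid-catalysed ketalisation with azeotropic removal of water is routine for β-chloro ketones.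

Step 4
Reactants: 5 2,2-bis(2-chloroethyl)-1,3-dioxolane
Product: 6 2,2-diethenyl-1,3-dioxolane
Conditions: KOtBu, DMSO, rt; distillation
Reagents that add atoms: none
Why: Twofold E2 dehydrochlorination with a bulky base should give the divinyl ketal, in which the ketal carbon (future C3) is not a stereocentre.

Step 5
Reactants: 6 2,2-diethenyl-1,3-dioxolane; 3 (1R,6S)-3-iodo-4,7,7-trimethylbicyclo[4.1.0]hept-3-en-2-one
Product: 8 (1R,6S)-3-[2-(2-ethenyl-1,3-dioxolan-2-yl)ethyl]-4,7,7-trimethylbicyclo[4.1.0]hept-3-en-2-one, via B-alkyl-9-BBN adduct 7 (not isolated)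
Conditions: 6 (3 equiv), 9-BBN-H, THF, 0 °C → rt; then 3, Pd(dppf)Cl2, AsPh3, Cs2CO3, DMF/H2O, rt
Reagents that add atoms: none
Why: Anti-Markovnikov hydroboration of one vinyl group (excess diene suppresses double addition) followed by B-alkyl Suzuki–Miyaura coupling with the α-iodoenone should form the C10–C1 bond.

Step 6
Reactants: 8 (1R,6S)-3-[2-(2-ethenyl-1,3-dioxolan-2-yl)ethyl]-4,7,7-trimethylbicyclo[4.1.0]hept-3-en-2-one
Product: 10 3,3-(ethylenedioxy)-8,11-cyclo-10βH-eremophilan-9-one (cyclopropane β; 7αH; 8αH; cis-decalin), via C4 secondary alkyl radical 9 (not isolated)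
Conditions: Fe(acac)3 (0.3 equiv), PhSiH3, EtOH/ethylene glycol (5:1), 60 °C, high dilution; then NaOMe (cat.), MeOH, rt
Reagents that add atoms: none
Why: The iron hydride formed from Fe(acac)3 and PhSiH3 transfers a hydrogen atom to the terminal vinyl carbon (C15), giving the secondary C4 radical 9, which adds to C5, the β-carbon of the C10=C5–C9=O enone; the α-keto radical at C10 is reduced by divalent iron to the trivalent iron enolate and protonated by ethanol, which is a hydrogen-atom-transfer-initiated intramolecular Giese reaction (reductive olefin–enone coupling). Ring A closes in the 6-endo-trig mode, favoured over 5-exo because the nucleophilic radical attacks the electrophilic β-carbon and C10 is fully substituted. The quaternary centre C5 is set by the cyclopropane: its endo methyl covers the β face of ring B, so C4 arrives on the α face and C14 stays β. C4 should form through a chair-like transition state with its methyl pseudo-equatorial (β, cis to C14) and is corrected thermodynamically next to the C3 ketone in step 8; C10 is set by the NaOMe equilibration to the cis-fused ketone, because trans fusion would push C14 axially against the cyclopropane. The selectivity needed is hydrogen-atom transfer to the vinyl group only and ring closure faster than reduction of the radical; the first is secured because the isopropenyl group is still latent in the cyclopropane and the enone is tetrasubstituted and electron-poor, the second by dilution and the six-membered closure.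

Step 7
Reactants: 10 3,3-(ethylenedioxy)-8,11-cyclo-10βH-eremophilan-9-one
Product: 11 3,3-(ethylenedioxy)-8,11-cyclo-10βH-eremophilan-9ξ-ol (C9 epimers)
Conditions: NaBH4, MeOH/THF, 0 °C → rt
Reagents that add atoms: none
Why: Hydride reduction of the only free ketone (C3 is masked as the dioxolane) gives the cyclopropyl carbinol, whose C9 configuration is immaterial because C9 is ionised in step 8.

Step 8
Reactants: 11 3,3-(ethylenedioxy)-8,11-cyclo-10βH-eremophilan-9ξ-ol
Product: 13 11-hydroxy-10βH-eremophil-8-en-3-one, via homoallylic alcohol ketal 12 (not isolated)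
Conditions: 1 M HClO4, THF/H2O, 0 °C → rt
Reagents that add atoms: water O
Why: Cyclopropylcarbinyl–homoallyl rearrangement (Julia type): the C9 cation opens the C8–C11 bond, which is aligned with its empty orbital, to the tertiary C11 cation that water captures, leaving the C8=C9 alkene and C7 untouched; the same acid hydrolyses the dioxolane and equilibrates C4 to the equatorial β-methyl by enolisation.

Step 9
Reactants: 13 11-hydroxy-10βH-eremophil-8-en-3-one
Product: 14 8β,9β,11-trihydroxy-10βH-eremophilan-3-one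
Conditions: K2OsO4·2H2O (cat.), NMO, acetone/H2O, rt
Reagents that add atoms: N-methylmorpholine N-oxide C[N+]1([O-])CCOCC1; water O
Why: Catalytic osmium syn-dihydroxylation of the only alkene should occur on the convex β face (ring A is folded over the α face at C9/C10, and the C11 hydroxyl lies on the β side), giving both hydroxyls cis to the C7 substituent.

Step 10
Reactants: 14 8β,9β,11-trihydroxy-10βH-eremophilan-3-one
Product: 15 11-hydroxy-8β,9β-(isopropylidenedioxy)-10βH-eremophilan-3-one
Conditions: 2,2-dimethoxypropane, PPTS (cat.), CH2Cl2, rt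
Reagents that add atoms: 2,2-dimethoxypropane COC(C)(C)OC
Why: Acetonide formation is selective for the cis-1,2-diol (five-membered ring) and leaves the tertiary alcohol free.

Step 11
Reactants: 15 11-hydroxy-8β,9β-(isopropylidenedioxy)-10βH-eremophilan-3-one
Product: 16 8β,9β-(isopropylidenedioxy)-10βH-eremophil-11-en-3-one
Conditions: SOCl2, pyridine, CH2Cl2, −20 → 0 °C
Reagents that add atoms: none
Why: Dehydration through the tertiary chlorosulfite with pyridine should remove one of the six accessible methyl hydrogens in preference to the single hindered C7 hydrogen and so unveil the isopropenyl group; any isopropylidene isomer is removed on AgNO3-impregnated silica.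

Step 12
Reactants: 16 8β,9β-(isopropylidenedioxy)-10βH-eremophil-11-en-3-one
Product: 17 8β,9β-(isopropylidenedioxy)-10βH-eremophil-11-en-3α-ol
Conditions: Li, liquid NH3, THF, EtOH, −78 °C; NH4Cl
Reagents that add atoms: none
Why: Dissolving-metal reduction gives the thermodynamic equatorial 3α-alcohol (trans to C15), since an axial 3β-hydroxyl would be syn-diaxial to C14; the isolated alkene and the acetonide are inert.

Step 13
Reactants: 18 (R)-pent-4-yn-2-ol; 19 angelic acid
Product: 21 (R)-pent-4-yn-2-yl angelate, via angelic 2,4,6-trichlorobenzoic anhydride 20 (not isolated)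
Conditions: 2,4,6-trichlorobenzoyl chloride, Et3N, toluene, rt; then 18, toluene, 80 °C
Reagents that add atoms: none
Why: Yamaguchi esterification without DMAP acylates the alcohol with retention at the carbinol carbon and should avoid angelate-to-tiglate isomerisation.

Step 14
Reactants: 21 (R)-pent-4-yn-2-yl angelate
Product: 23 (R)-5-(angeloyloxy)hex-2-ynoic acid, via cesium ynoate 22 (not isolated)
Conditions: AgI (cat.), Cs2CO3, CO2 (1 atm), DMF, 50 °C; then 1 M HCl
Reagents that add atoms: carbon dioxide O=C=O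
Why: Silver-catalysed carboxylation of the terminal alkyne with CO2 under carbonate base should give the propiolic acid without a strong base that would attack the angelate.

Step 15
Reactants: 17 8β,9β-(isopropylidenedioxy)-10βH-eremophil-11-en-3α-ol; 23 (R)-5-(angeloyloxy)hex-2-ynoic acid
Product: 24 3α-[(5R)-5-(angeloyloxy)hex-2-ynoyloxy]-8β,9β-(isopropylidenedioxy)-10βH-eremophil-11-ene
Conditions: DCC, DMAP (cat.), CH2Cl2, −20 → 0 °C
Reagents that add atoms: none
Why: Steglich esterification of the single free (equatorial) hydroxyl; the ynoic acid has no alkene geometry to lose on activation.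

Step 16
Reactants: 24 3α-[(5R)-5-(angeloyloxy)hex-2-ynoyloxy]-8β,9β-(isopropylidenedioxy)-10βH-eremophil-11-ene
Product: 25 3α-[(2Z,5R)-5-(angeloyloxy)hex-2-enoyloxy]-8β,9β-(isopropylidenedioxy)-10βH-eremophil-11-ene
Conditions: H2 (1 atm), Pd/CaCO3 poisoned with Pb(OAc)2 (Lindlar catalyst), quinoline, EtOAc, rt
Reagents that add atoms: none
Why: Lindlar semi-hydrogenation adds H2 syn to the ynoate and should give the (Z)-enoate, the alkyne being reduced much faster than the 1,1-disubstituted and trisubstituted alkenes.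

Step 17
Reactants: 25 3α-[(2Z,5R)-5-(angeloyloxy)hex-2-enoyloxy]-8β,9β-(isopropylidenedioxy)-10βH-eremophil-11-ene
Product: 26 CNP0395983.1
Conditions: AcOH/H2O (4:1), 40 °C
Reagents that add atoms: none
Why: Mild acid hydrolysis of the acetonide frees the cis-diol without affecting the two esters or the alkene geometries.

## Compound list

1 | (+)-3-carene, (1S,6R)-3,7,7-trimethylbicyclo[4.1.0]hept-3-ene | CC1=CC[C@@H]2[C@H](C1)C2(C)C | starting material
2 | car-3-en-5-one, (1R,6S)-4,7,7-trimethylbicyclo[4.1.0]hept-3-en-2-one | CC1=CC(=O)[C@@H]2[C@H](C1)C2(C)C | intermediate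
3 | (1R,6S)-3-iodo-4,7,7-trimethylbicyclo[4.1.0]hept-3-en-2-one | CC1=C(I)C(=O)[C@@H]2[C@H](C1)C2(C)C | intermediate
4 | 1,5-dichloropentan-3-one | O=C(CCCl)CCCl | starting material
5 | 2,2-bis(2-chloroethyl)-1,3-dioxolane | ClCCC1(CCCl)OCCO1 | intermediate
6 | 2,2-diethenyl-1,3-dioxolane | C=CC1(C=C)OCCO1 | intermediate
7 | 9-[2-(2-ethenyl-1,3-dioxolan-2-yl)ethyl]-9-borabicyclo[3.3.1]nonane (not isolated) | C=CC1(CCB2C3CCCC2CCC3)OCCO1 | intermediate
8 | (1R,6S)-3-[2-(2-ethenyl-1,3-dioxolan-2-yl)ethyl]-4,7,7-trimethylbicyclo[4.1.0]hept-3-en-2-one | CC1=C(CCC3(C=C)OCCO3)C(=O)[C@@H]2[C@H](C1)C2(C)C | intermediate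
9 | C4 secondary alkyl radical of 8 after hydrogen-atom transfer to C15 (not isolated) | CC1=C(CCC3([CH]C)OCCO3)C(=O)[C@@H]2[C@H](C1)C2(C)C | intermediate
10 | 3,3-(ethylenedioxy)-8,11-cyclo-10βH-eremophilan-9-one (cyclopropane β, 7αH, 8αH, 4β- and 5β-methyl, cis-decalin) | C[C@H]1C2(OCCO2)CC[C@@H]3C(=O)[C@@H]4[C@H](C[C@]13C)C4(C)C | intermediate
11 | 3,3-(ethylenedioxy)-8,11-cyclo-10βH-eremophilan-9ξ-ol (both C9 epimers) | C[C@H]1C2(OCCO2)CC[C@@H]3C(O)[C@@H]4[C@H](C[C@]13C)C4(C)C | intermediate
12 | 3,3-(ethylenedioxy)-10βH-eremophil-8-en-11-ol (not isolated) | C[C@H]1C2(OCCO2)CC[C@@H]3C=C[C@H](C[C@]13C)C(C)(C)O | intermediate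
13 | 11-hydroxy-10βH-eremophil-8-en-3-one | C[C@H]1C(=O)CC[C@@H]2C=C[C@H](C[C@]12C)C(C)(C)O | intermediate
14 | 8β,9β,11-trihydroxy-10βH-eremophilan-3-one | C[C@H]1C(=O)CC[C@@H]2[C@@H](O)[C@@H](O)[C@H](C[C@]12C)C(C)(C)O | intermediate
15 | 11-hydroxy-8β,9β-(isopropylidenedioxy)-10βH-eremophilan-3-one | C[C@H]1C(=O)CC[C@@H]2[C@H]3OC(C)(C)O[C@H]3[C@H](C[C@]12C)C(C)(C)O | intermediate
16 | 8β,9β-(isopropylidenedioxy)-10βH-eremophil-11-en-3-one | C[C@H]1C(=O)CC[C@@H]2[C@H]3OC(C)(C)O[C@H]3[C@H](C[C@]12C)C(C)=C | intermediate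
17 | 8β,9β-(isopropylidenedioxy)-10βH-eremophil-11-en-3α-ol | C[C@H]1[C@H](O)CC[C@@H]2[C@H]3OC(C)(C)O[C@H]3[C@H](C[C@]12C)C(C)=C | intermediate
18 | (R)-pent-4-yn-2-ol | C[C@@H](O)CC#C | starting material
19 | angelic acid, (Z)-2-methylbut-2-enoic acid | C/C=C(/C)C(O)=O | starting material
20 | angelic 2,4,6-trichlorobenzoic anhydride (not isolated) | C/C=C(/C)C(=O)OC(=O)c1c(Cl)cc(Cl)cc1Cl | intermediate
21 | (R)-pent-4-yn-2-yl angelate | C/C=C(/C)C(=O)O[C@H](C)CC#C | intermediate
22 | cesium (R)-5-(angeloyloxy)hex-2-ynoate (not isolated) | C/C=C(/C)C(=O)O[C@H](C)CC#CC(=O)[O-].[Cs+] | intermediate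
23 | (R)-5-(angeloyloxy)hex-2-ynoic acid | C/C=C(/C)C(=O)O[C@H](C)CC#CC(O)=O | intermediate
24 | 3α-[(5R)-5-(angeloyloxy)hex-2-ynoyloxy]-8β,9β-(isopropylidenedioxy)-10βH-eremophil-11-ene | C=C(C)[C@H]1C[C@@]2(C)[C@H](CC[C@@H](OC(=O)C#CC[C@@H](C)OC(=O)/C(C)=C\C)[C@@H]2C)[C@H]3OC(C)(C)O[C@@H]13 | intermediate
25 | 3α-[(2Z,5R)-5-(angeloyloxy)hex-2-enoyloxy]-8β,9β-(isopropylidenedioxy)-10βH-eremophil-11-ene | C=C(C)[C@H]1C[C@@]2(C)[C@H](CC[C@@H](OC(=O)/C=C\C[C@@H](C)OC(=O)/C(C)=C\C)[C@@H]2C)[C@H]3OC(C)(C)O[C@@H]13 | intermediate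
26 | CNP0395983.1, 3α-[(2Z,5R)-5-(angeloyloxy)hex-2-enoyloxy]-10βH-eremophil-11-ene-8β,9β-diol | C=C(C)[C@H]1C[C@@]2(C)[C@H](CC[C@@H](OC(=O)/C=C\C[C@@H](C)OC(=O)/C(C)=C\C)[C@@H]2C)[C@@H](O)[C@H]1O | target

## Step count and risks

Total steps: 17. Longest linear sequence: 13 (steps 1, 2, 5–12, 15–17 from (+)-3-carene; the branch from 1,5-dichloropentan-3-one is equally long).

Steps most likely to fail:

1. Step 6 (key step). The C4 radical may be reduced before it closes the ring, so that the vinyl group is simply hydrogenated, because addition to the fully substituted β-carbon is slow. Fallback by polar chemistry, from 8 back to 10: diimide (KO2CN=NCO2K, AcOH, MeOH) saturates the vinyl group to the ethyl ketal (1R,6S)-3-[2-(2-ethyl-1,3-dioxolan-2-yl)ethyl]-4,7,7-trimethylbicyclo[4.1.0]hept-3-en-2-one F1. PPTS in wet acetone then frees (1R,6S)-4,7,7-trimethyl-3-(3-oxopentyl)bicyclo[4.1.0]hept-3-en-2-one F2. Catalytic KOtBu in t-BuOH/THF should bring about the intramolecular Michael addition of the ethyl ketone enolate (C4) to C5, again anti to the cyclopropane and under thermodynamic control at C4 and C10, giving 8,11-cyclo-10βH-eremophilane-3,9-dione F3. The unconjugated, less hindered C3 carbonyl is then ketalised selectively (1,2-bis(trimethylsilyloxy)ethane, cat. TMSOTf, CH2Cl2, −78 °C), which returns to 10.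

2. Step 8. The C11 cation may lose a proton instead of being hydrated, or the cyclopropylcarbinyl cation may rearrange along other paths. Fallback without a cation at C9, from 2 back to 12: cold aqueous H2SO4 (homoconjugate hydration of the cyclopropyl enone) should give (S)-5-(2-hydroxypropan-2-yl)-3-methylcyclohex-2-en-1-one F4. Iodination as in step 2 gives (S)-5-(2-hydroxypropan-2-yl)-2-iodo-3-methylcyclohex-2-en-1-one F5, and Suzuki coupling with 7 as in step 5 gives (S)-2-[2-(2-ethenyl-1,3-dioxolan-2-yl)ethyl]-5-(2-hydroxypropan-2-yl)-3-methylcyclohex-2-en-1-one F6. The cyclisation conditions of step 6, now steered by the equatorial C7 substituent (attack trans to it), give 3,3-(ethylenedioxy)-11-hydroxy-10βH-eremophilan-9-one F7. TsNHNH2 in EtOH gives its tosylhydrazone F8, and a Shapiro reaction (n-BuLi, THF, −78 → 0 °C; H2O) gives the C8=C9 alkene 12, which is hydrolysed to 13 with the acid of step 8.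

3. Step 11. Loss of the C7 proton may compete, giving the isopropylidene isomer and erasing the C7 stereocentre. Fallback by concerted syn-elimination, from 15 back to 16: Ac2O with cat. Sc(OTf)3 (MeCN, −20 °C) gives the tertiary acetate 11-acetoxy-8β,9β-(isopropylidenedioxy)-10βH-eremophilan-3-one F9. Flash vacuum pyrolysis (about 450 °C) then expels acetic acid through a cyclic transition state that can reach six methyl hydrogens but only one hindered ring hydrogen, giving 16.

Further compounds
F1 | step 6 | (1R,6S)-3-[2-(2-ethyl-1,3-dioxolan-2-yl)ethyl]-4,7,7-trimethylbicyclo[4.1.0]hept-3-en-2-one | CC1=C(CCC3(CC)OCCO3)C(=O)[C@@H]2[C@H](C1)C2(C)C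
F2 | step 6 | (1R,6S)-4,7,7-trimethyl-3-(3-oxopentyl)bicyclo[4.1.0]hept-3-en-2-one | CC1=C(CCC(=O)CC)C(=O)[C@@H]2[C@H](C1)C2(C)C
F3 | step 6 | 8,11-cyclo-10βH-eremophilane-3,9-dione | C[C@H]1C(=O)CC[C@@H]3C(=O)[C@@H]4[C@H](C[C@]13C)C4(C)C
F4 | step 8 | (S)-5-(2-hydroxypropan-2-yl)-3-methylcyclohex-2-en-1-one | CC1=CC(=O)C[C@H](C1)C(C)(C)O
F5 | step 8 | (S)-5-(2-hydroxypropan-2-yl)-2-iodo-3-methylcyclohex-2-en-1-one | CC1=C(I)C(=O)C[C@H](C1)C(C)(C)O
F6 | step 8 | (S)-2-[2-(2-ethenyl-1,3-dioxolan-2-yl)ethyl]-5-(2-hydroxypropan-2-yl)-3-methylcyclohex-2-en-1-one | CC1=C(CCC2(C=C)OCCO2)C(=O)C[C@H](C1)C(C)(C)O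
F7 | step 8 | 3,3-(ethylenedioxy)-11-hydroxy-10βH-eremophilan-9-one | C[C@H]1C2(OCCO2)CC[C@@H]3C(=O)C[C@H](C[C@]13C)C(C)(C)O
F8 | step 8 | 3,3-(ethylenedioxy)-11-hydroxy-10βH-eremophilan-9-one tosylhydrazone | C[C@H]1C2(OCCO2)CC[C@@H]3C(=NNS(=O)(=O)c4ccc(C)cc4)C[C@H](C[C@]13C)C(C)(C)O
F9 | step 11 | 11-acetoxy-8β,9β-(isopropylidenedioxy)-10βH-eremophilan-3-one | C[C@H]1C(=O)CC[C@@H]2[C@H]3OC(C)(C)O[C@H]3[C@H](C[C@]12C)C(C)(C)OC(C)=O
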